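**Strategy**

The route rests on cutting the bond between C6 of the 5,6-dihydro-2H-pyran-2-one ring and the exocyclic alkene carbon C1' that carries CH2OAc. C6 is a secondary allylic carbinol carbon hidden in the lactone, next to the E-trisubstituted C1'=C2' alkene. A ligand-controlled Ni/Cr (Nozaki–Hiyama–Kishi) reductive union of two electrophilic carbons joins an (E)-2-iodoallyl acetate (C11, from nerol) to a (Z)-enoate aldehyde (C11): in one operation it forms C6–C1', sets C6 (R), keeps the alkene geometry, and the C6 alkoxide closes the lactone onto the cis-disposed C2 ester. Desilylation then gives the target.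

Key step: step 12

Remark on numbering: ring atoms are O1, C2(=O), C3, C4, C5, C6; the side chain runs from C1' (bearing CH2OAc) to C7' (CH2OH). The C5'=C6' alkene of the target is Z, so nerol (not geraniol) is the starting terpene.

Assumption: the enantiomer of the oxazoline–sulfonamide ligand that delivers the alkenyl group to the Si face of the aldehyde is assigned from the empirical model of this ligand class; the antipode is used if a test run shows the opposite sense.

**Route**

Step 1
Reactants: 1 nerol [(2Z)-3,7-dimethylocta-2,6-dien-1-ol]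
Product: 2 tert-butyl{[(2Z)-3,7-dimethylocta-2,6-dien-1-yl]oxy}dimethylsilane
Conditions: TBSCl, imidazole, CH2Cl2, 0 °C to rt
Reagents that add atoms: tert-butyldimethylsilyl chloride, CC(C)(C)[Si](C)(C)Cl
Why: Standard silylation of a primary allylic alcohol gives an ether that should survive organolithium, K2CO3/MeOH and Cr/Ni conditions and is removed last with fluoride.

Step 2
Reactants: 2 neryl TBS ether
Product: 3 racemic tert-butyl{[(2Z)-5-(3,3-dimethyloxiran-2-yl)-3-methylpent-2-en-1-yl]oxy}dimethylsilane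
Conditions: m-CPBA (1.0 equiv), CH2Cl2, −20 °C
Reagents that add atoms: m-chloroperbenzoic acid, O=C(OO)c1cccc(Cl)c1
Why: Prilezhaev epoxidation should prefer the remote, more electron-rich trisubstituted alkene over the one deactivated by the allylic oxygen; the new stereocentre is racemic and is excised in step 3.

Step 3
Reactants: 3 racemic 6,7-epoxide
Product: 4 (4Z)-6-[(tert-butyldimethylsilyl)oxy]-4-methylhex-4-enal
Conditions: H5IO6 (1.1 equiv), THF/Et2O, 0 °C, short reaction time
Reagents that add atoms: none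
Why: Periodic acid opens the epoxide to the diol and cleaves it (Malaprade cleavage) to the aldehyde and acetone, leaving the Z-alkene untouched.

Step 4
Reactants: 4 (4Z)-6-[(tert-butyldimethylsilyl)oxy]-4-methylhex-4-enal
Product: 5 tert-butyldimethyl{[(2Z)-3-methylhept-2-en-6-yn-1-yl]oxy}silane
Conditions: dimethyl (1-diazo-2-oxopropyl)phosphonate, K2CO3, MeOH, 0 °C to rt
Reagents that add atoms: Ohira–Bestmann reagent, COP(=O)(OC)C(=[N+]=[N-])C(C)=O
Why: Seyferth–Gilbert homologation in the Ohira–Bestmann form converts an enolizable aldehyde into the terminal alkyne under mild base that the silyl ether tolerates.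

Step 5
Reactants: 5 terminal alkyne
Product: 6 (6Z)-8-[(tert-butyldimethylsilyl)oxy]-6-methyloct-6-en-2-yn-1-ol
Conditions: n-BuLi, THF, −78 °C; (CH2O)n, −78 °C to rt; then H2O
Reagents that add atoms: paraformaldehyde (formaldehyde), C=O
Why: Addition of the lithium acetylide to formaldehyde is the standard hydroxymethylation of a terminal alkyne.

Step 6
Reactants: 6 propargylic alcohol
Product: 8 (2E,6Z)-8-[(tert-butyldimethylsilyl)oxy]-2-iodo-6-methylocta-2,6-dien-1-ol, via vinylstannane 7 (not isolated)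
Conditions: Bu3SnH, PdCl2(PPh3)2 (cat.), THF, 0 °C to rt; then I2, CH2Cl2, 0 °C
Reagents that add atoms: iodine, II; tributyltin hydride, CCCC[SnH](CCCC)CCCC (supplies H to 8 and the stannyl group of 7)
Why: Pd-catalysed hydrostannation adds H and Sn syn and should place tin on the alkyne carbon next to the hydroxymethyl group, and iododestannylation proceeds with retention, so iodine ends cis to H and CH2OH cis to the chain.

Step 7
Reactants: 8 iodo alcohol
Product: 9 (2E,6Z)-8-[(tert-butyldimethylsilyl)oxy]-2-iodo-6-methylocta-2,6-dien-1-yl acetate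
Conditions: Ac2O, pyridine, DMAP (cat.), CH2Cl2, 0 °C
Reagents that add atoms: acetic anhydride, CC(=O)OC(C)=O
Why: Acetylation of the only free hydroxyl installs the acetate of the target before the fragments are joined.

Step 8
Reactants: 10 methyl 2-[bis(2,2,2-trifluoroethoxy)phosphoryl]acetate; 11 5-bromo-2-methylpent-2-ene
Product: 12 racemic methyl 2-[bis(2,2,2-trifluoroethoxy)phosphoryl]-6-methylhept-5-enoate
Conditions: NaH, DMF, 0 °C; then 11, NaI (cat.), rt to 50 °C (10 in slight excess)
Reagents that add atoms: none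
Why: SN2 C-alkylation of the phosphonoacetate anion with a primary homoallylic halide gives the α-substituted Still–Gennari reagent, with excess 10 limiting dialkylation.

Step 9
Reactants: 12 alkylated phosphonate; 13 3-[(tert-butyldimethylsilyl)oxy]propanal
Product: 14 methyl (2Z)-5-[(tert-butyldimethylsilyl)oxy]-2-(4-methylpent-3-en-1-yl)pent-2-enoate
Conditions: KHMDS, 18-crown-6, THF, −78 °C
Reagents that add atoms: none
Why: Still–Gennari modification of the Horner–Wadsworth–Emmons reaction, where fast irreversible elimination from the trifluoroethyl phosphonate adduct should place the ester cis to the aldehyde-derived chain (Z).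

Step 10
Reactants: 14 Z-enoate silyl ether
Product: 15 methyl (2Z)-5-hydroxy-2-(4-methylpent-3-en-1-yl)pent-2-enoate
Conditions: HF·pyridine, pyridine, THF, 0 °C
Reagents that add atoms: none
Why: Buffered fluoride desilylation frees the primary alcohol without the acid or heat that would close it onto the cis ester.

Step 11
Reactants: 15 Z-hydroxy ester
Product: 16 methyl (2Z)-2-(4-methylpent-3-en-1-yl)-5-oxopent-2-enoate
Conditions: Dess–Martin periodinane, pyridine, CH2Cl2, 0 °C; used at once
Reagents that add atoms: none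
Why: Dess–Martin oxidation under buffered, non-enolizing conditions should give the β,γ-unsaturated aldehyde without moving the C3=C4 alkene.

Step 12
Reactants: 9 iodoallyl acetate; 16 aldehyde ester
Product: 18 (2E,6Z)-8-[(tert-butyldimethylsilyl)oxy]-6-methyl-2-[(2R)-5-(4-methylpent-3-en-1-yl)-6-oxo-3,6-dihydro-2H-pyran-2-yl]octa-2,6-dien-1-yl acetate, via open-chain hydroxy ester 17 (not isolated)
Conditions: CrCl2 (10 mol %), chiral oxazoline–sulfonamide ligand (Kishi type, 11 mol %), proton sponge (11 mol %), NiCl2(2,9-dimethylphenanthroline) (2 mol %), Mn (2 equiv), Cp2ZrCl2 (1.2 equiv), LiCl, MeCN, rt; aqueous work-up; PPTS (cat.), CH2Cl2, rt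
Reagents that add atoms: none
Why: Ni(0) inserts into the C–I bond of 9 with retention of the E geometry and passes the alkenyl group to Cr(III) held by the chiral ligand, and this non-basic alkenylchromium adds to the aldehyde carbon C6 of 16, a reductive union of two electrophilic carbons whose closest known type is the catalytic asymmetric Nozaki–Hiyama–Kishi reaction (Mn as terminal reductant, Cp2ZrCl2 releasing the alkoxide for turnover). The C6 stereocentre is under ligand control: Si-face delivery gives (R), because C1' outranks C5. The C6 alkoxide of 17 then closes the dihydropyranone by 6-exo-trig acyl substitution on the methyl ester, which the Z geometry of C3=C4 holds cis to the C5–C6 arm. The step needs chemoselectivity for the aldehyde over ester, acetate and silyl ether, which the low nucleophilicity of organochromium(III) should secure, and the same low basicity should keep the doubly activated C5 methylene of 16 from enolizing. The allylic acetate should survive because Ni(0) inserts into C(sp2)–I much faster than it ionizes an allylic ester.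

Step 13
Reactants: 18 lactone silyl ether
Product: 19 (2E,6Z)-8-hydroxy-6-methyl-2-[(2R)-5-(4-methylpent-3-en-1-yl)-6-oxo-3,6-dihydro-2H-pyran-2-yl]octa-2,6-dien-1-yl acetate (target)
Conditions: HF·pyridine, pyridine, THF, 0 °C to rt
Reagents that add atoms: none
Why: Buffered fluoride removes the primary allylic TBS ether while acetate, lactone and the C6 stereocentre are untouched.

**Compound list**

1 | nerol, (2Z)-3,7-dimethylocta-2,6-dien-1-ol | CC(C)=CCC/C(C)=C\CO | starting material
2 | tert-butyl{[(2Z)-3,7-dimethylocta-2,6-dien-1-yl]oxy}dimethylsilane | CC(C)=CCC/C(C)=C\CO[Si](C)(C)C(C)(C)C | intermediate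
3 | racemic tert-butyl{[(2Z)-5-(3,3-dimethyloxiran-2-yl)-3-methylpent-2-en-1-yl]oxy}dimethylsilane | CC1(C)OC1CC/C(C)=C\CO[Si](C)(C)C(C)(C)C | intermediate
4 | (4Z)-6-[(tert-butyldimethylsilyl)oxy]-4-methylhex-4-enal | O=CCC/C(C)=C\CO[Si](C)(C)C(C)(C)C | intermediate
5 | tert-butyldimethyl{[(2Z)-3-methylhept-2-en-6-yn-1-yl]oxy}silane | C#CCC/C(C)=C\CO[Si](C)(C)C(C)(C)C | intermediate
6 | (6Z)-8-[(tert-butyldimethylsilyl)oxy]-6-methyloct-6-en-2-yn-1-ol | OCC#CCC/C(C)=C\CO[Si](C)(C)C(C)(C)C | intermediate
7 | (2E,6Z)-8-[(tert-butyldimethylsilyl)oxy]-6-methyl-2-(tributylstannyl)octa-2,6-dien-1-ol | OC/C(=C\CC/C(C)=C\CO[Si](C)(C)C(C)(C)C)[Sn](CCCC)(CCCC)CCCC | intermediate (not isolated)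
8 | (2E,6Z)-8-[(tert-butyldimethylsilyl)oxy]-2-iodo-6-methylocta-2,6-dien-1-ol | OC/C(I)=C\CC/C(C)=C\CO[Si](C)(C)C(C)(C)C | intermediate
9 | (2E,6Z)-8-[(tert-butyldimethylsilyl)oxy]-2-iodo-6-methylocta-2,6-dien-1-yl acetate | CC(=O)OC/C(I)=C\CC/C(C)=C\CO[Si](C)(C)C(C)(C)C | intermediate
10 | methyl 2-[bis(2,2,2-trifluoroethoxy)phosphoryl]acetate | COC(=O)CP(=O)(OCC(F)(F)F)OCC(F)(F)F | starting material
11 | 5-bromo-2-methylpent-2-ene | CC(C)=CCCBr | starting material
12 | racemic methyl 2-[bis(2,2,2-trifluoroethoxy)phosphoryl]-6-methylhept-5-enoate | COC(=O)C(CCC=C(C)C)P(=O)(OCC(F)(F)F)OCC(F)(F)F | intermediate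
13 | 3-[(tert-butyldimethylsilyl)oxy]propanal | O=CCCO[Si](C)(C)C(C)(C)C | starting material
14 | methyl (2Z)-5-[(tert-butyldimethylsilyl)oxy]-2-(4-methylpent-3-en-1-yl)pent-2-enoate | COC(=O)/C(CCC=C(C)C)=C\CCO[Si](C)(C)C(C)(C)C | intermediate
15 | methyl (2Z)-5-hydroxy-2-(4-methylpent-3-en-1-yl)pent-2-enoate | COC(=O)/C(CCC=C(C)C)=C\CCO | intermediate
16 | methyl (2Z)-2-(4-methylpent-3-en-1-yl)-5-oxopent-2-enoate | COC(=O)/C(CCC=C(C)C)=C\CC=O | intermediate
17 | methyl (2Z,5R,6E,10Z)-6-(acetoxymethyl)-12-[(tert-butyldimethylsilyl)oxy]-5-hydroxy-10-methyl-2-(4-methylpent-3-en-1-yl)dodeca-2,6,10-trienoate | COC(=O)/C(CCC=C(C)C)=C\C[C@@H](O)/C(COC(C)=O)=C/CC/C(C)=C\CO[Si](C)(C)C(C)(C)C | intermediate (not isolated)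
18 | (2E,6Z)-8-[(tert-butyldimethylsilyl)oxy]-6-methyl-2-[(2R)-5-(4-methylpent-3-en-1-yl)-6-oxo-3,6-dihydro-2H-pyran-2-yl]octa-2,6-dien-1-yl acetate | CC(=O)OC/C(=C\CC/C(C)=C\CO[Si](C)(C)C(C)(C)C)[C@H]1CC=C(CCC=C(C)C)C(=O)O1 | intermediate
19 | (2E,6Z)-8-hydroxy-6-methyl-2-[(2R)-5-(4-methylpent-3-en-1-yl)-6-oxo-3,6-dihydro-2H-pyran-2-yl]octa-2,6-dien-1-yl acetate | CC(=O)OC/C(=C\CC/C(C)=C\CO)[C@H]1CC=C(CCC=C(C)C)C(=O)O1 | target

**Totals**

Total step count: 13. Longest linear sequence: 9 steps (steps 1–7, 12, 13); steps 8–11 form the second branch, which converges at step 12.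

**Steps most likely to fail, with fallbacks**

Step 12. The addition may show poor facial selectivity, because the aldehyde is unbranched and the alkenyl iodide trisubstituted, and the alkenyl-metal may lose acetate by β-elimination toward an allene. The fallback sets out from 8 and comes back at 18. Compound 8 would be silylated (TESCl, imidazole) to the triethylsilyl ether F1. Iodine–lithium exchange (t-BuLi, Et2O, −78 °C), transmetalation to zinc (ZnBr2) and amino-alcohol-catalysed addition to 16 ((−)-MIB type, with a diamine to sequester lithium halide), followed by lactonization, would give the lactone triethylsilyl ether F2. Selective cleavage of the TES ether (PPTS, MeOH, 0 °C) would give the primary alcohol F3, and acetylation (Ac2O, pyridine) would return to 18.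

Step 11. The C3=C4 alkene may migrate into conjugation with the new aldehyde through enolization at C5, which is α to the aldehyde and γ to the ester, and 15 may lactonize before it is oxidized. The fallback sets out from 14 and comes back at 18, carrying C2 at the alcohol oxidation level so that no vinylogous activation exists. DIBAL-H would reduce 14 to the allylic alcohol F4, and NaH/PMBCl would give the 4-methoxybenzyl ether F5. TBAF would give the primary alcohol F6 and Dess–Martin oxidation the aldehyde F7. The Ni/Cr coupling of step 12 with 9 would then give the secondary allylic alcohol F8. DDQ (CH2Cl2, pH 7 buffer) would give the diol F9, and TEMPO/PhI(OAc)2 would oxidize only the primary allylic alcohol, the resulting lactol being oxidized on to lactone 18.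

Step 6. Hydrostannation may lack regiocontrol and place tin on the alkyne carbon remote from the hydroxymethyl group. The fallback sets out from 5 and comes back at 8. Alkyne 5 would be carboxylated (n-BuLi, ClCO2Me) to the ynoate F10. Pd(PPh3)4/Bu3SnH, which is reliably α-selective and syn on alkynoates, would give the α-stannyl enoate F11. Iodine would give the iodo enoate F12, and DIBAL-H at −78 °C would reduce the ester to 8.

**Further compounds**

F1 | step 12 | (2E,6Z)-8-[(tert-butyldimethylsilyl)oxy]-2-iodo-6-methyl-1-[(triethylsilyl)oxy]octa-2,6-diene | CC[Si](CC)(CC)OC/C(I)=C\CC/C(C)=C\CO[Si](C)(C)C(C)(C)C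
F2 | step 12 | (6R)-6-{(2E,6Z)-8-[(tert-butyldimethylsilyl)oxy]-6-methyl-1-[(triethylsilyl)oxy]octa-2,6-dien-2-yl}-3-(4-methylpent-3-en-1-yl)-5,6-dihydro-2H-pyran-2-one | CC[Si](CC)(CC)OC/C(=C\CC/C(C)=C\CO[Si](C)(C)C(C)(C)C)[C@H]1CC=C(CCC=C(C)C)C(=O)O1
F3 | step 12 | (6R)-6-{(2E,6Z)-8-[(tert-butyldimethylsilyl)oxy]-1-hydroxy-6-methylocta-2,6-dien-2-yl}-3-(4-methylpent-3-en-1-yl)-5,6-dihydro-2H-pyran-2-one | OC/C(=C\CC/C(C)=C\CO[Si](C)(C)C(C)(C)C)[C@H]1CC=C(CCC=C(C)C)C(=O)O1
F4 | step 11 | (2Z)-5-[(tert-butyldimethylsilyl)oxy]-2-(4-methylpent-3-en-1-yl)pent-2-en-1-ol | OC/C(CCC=C(C)C)=C\CCO[Si](C)(C)C(C)(C)C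
F5 | step 11 | tert-butyl{[(3Z)-5-[(4-methoxybenzyl)oxy]-4-(4-methylpent-3-en-1-yl)pent-3-en-1-yl]oxy}dimethylsilane | COc1ccc(COC/C(CCC=C(C)C)=C\CCO[Si](C)(C)C(C)(C)C)cc1
F6 | step 11 | (3Z)-5-[(4-methoxybenzyl)oxy]-4-(4-methylpent-3-en-1-yl)pent-3-en-1-ol | COc1ccc(COC/C(CCC=C(C)C)=C\CCO)cc1
F7 | step 11 | (3Z)-5-[(4-methoxybenzyl)oxy]-4-(4-methylpent-3-en-1-yl)pent-3-enal | COc1ccc(COC/C(CCC=C(C)C)=C\CC=O)cc1
F8 | step 11 | (2E,6Z)-8-[(tert-butyldimethylsilyl)oxy]-2-[(1R,3Z)-1-hydroxy-5-[(4-methoxybenzyl)oxy]-4-(4-methylpent-3-en-1-yl)pent-3-en-1-yl]-6-methylocta-2,6-dien-1-yl acetate | COc1ccc(COC/C(CCC=C(C)C)=C\C[C@@H](O)/C(COC(C)=O)=C/CC/C(C)=C\CO[Si](C)(C)C(C)(C)C)cc1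
F9 | step 11 | (2E,6Z)-8-[(tert-butyldimethylsilyl)oxy]-2-[(1R,3Z)-1,5-dihydroxy-4-(4-methylpent-3-en-1-yl)pent-3-en-1-yl]-6-methylocta-2,6-dien-1-yl acetate | OC/C(CCC=C(C)C)=C\C[C@@H](O)/C(COC(C)=O)=C/CC/C(C)=C\CO[Si](C)(C)C(C)(C)C
F10 | step 6 | methyl (6Z)-8-[(tert-butyldimethylsilyl)oxy]-6-methyloct-6-en-2-ynoate | COC(=O)C#CCC/C(C)=C\CO[Si](C)(C)C(C)(C)C
F11 | step 6 | methyl (2E,6Z)-8-[(tert-butyldimethylsilyl)oxy]-6-methyl-2-(tributylstannyl)octa-2,6-dienoate | COC(=O)/C(=C\CC/C(C)=C\CO[Si](C)(C)C(C)(C)C)[Sn](CCCC)(CCCC)CCCC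
F12 | step 6 | methyl (2E,6Z)-8-[(tert-butyldimethylsilyl)oxy]-2-iodo-6-methylocta-2,6-dienoate | COC(=O)/C(I)=C\CC/C(C)=C\CO[Si](C)(C)C(C)(C)C
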